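**Retrosynthetic overview**

1. Thymol numbering is used for the side chain (C8 = quaternary benzylic carbon, C9 = oxirane CH2, C10 = CH2O). Target ⇒ alkene diester by disconnecting both oxirane C–O bonds: the oxirane is closed last by enantioselective oxygen-atom transfer to the C8=C9 olefin of the fully acylated 8,9-dehydrothymol, the event an oxygenase performs in the plant, and this step alone sets C8 (R).
2. Alkene diester ⇒ phenol/allylic diol by two acyl C–O disconnections: angelate on the phenoxide first, tiglate on the primary alcohol second.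
3. Diol ⇒ aryl–C8 bond: Suzuki–Miyaura union of an ortho-bromophenol (through its pinacol boronate) with 2-bromoallyl alcohol.
4. Bromophenol ⇒ 4-methoxy-3-methylphenol by ortho-bromination.
5. Ring order: the benzene ring is bought intact; the oxirane is the only ring formed, in the final step.

The facial sense of the iron catalyst in step 5 is checked by chiral HPLC against the tartrate-derived reference (fallback to step 5); the ligand/amino acid pair that furnishes the (R)-epoxide is the one used.

**Route**

Step 1
Reactants: 1 4-methoxy-3-methylphenol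
Product: 2 2-bromo-4-methoxy-5-methylphenol
Conditions: NBS (1.0 equiv), CH2Cl2, 0 °C
Reagents that add atoms: N-bromosuccinimide, O=C1CCC(=O)N1Br
Why: Electrophilic aromatic bromination directed by the free hydroxyl: of its two ortho positions C6 is also para to the methyl and unhindered whereas C2 is wedged between OH and CH3, and the position ortho to the weaker OMe director does not compete, so one equivalent of NBS gives the 2-bromo isomer; no stereocentre is formed.

Step 2
Reactants: 2 2-bromo-4-methoxy-5-methylphenol; 3 bis(pinacolato)diboron; 4 2-bromoprop-2-en-1-ol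
Product: 6 2-(3-hydroxyprop-1-en-2-yl)-4-methoxy-5-methylphenol, via aryl pinacol boronate 5 (not isolated)
Conditions: 3 (1.1 equiv), Pd(dppf)Cl2 (3 mol%), KOAc, 1,4-dioxane, 90 °C; then 4 (1.2 equiv), aq. K3PO4, 80 °C, one pot
Reagents that add atoms: none
Why: One-pot Miyaura borylation then Suzuki–Miyaura coupling: the aryl bromide becomes the pinacol boronate, which transmetalates under aqueous phosphate and couples with the vinylic bromide of 4 (free OH groups are tolerated and an allylic alcohol is not ionised by zerovalent palladium), giving the 1,1-disubstituted 2-arylallyl alcohol with no stereocentre.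

Step 3
Reactants: 6 2-(3-hydroxyprop-1-en-2-yl)-4-methoxy-5-methylphenol; 7 angelic acid [(Z)-2-methylbut-2-enoic acid]; 8 2,4,6-trichlorobenzoyl chloride
Product: 10 2-(3-hydroxyprop-1-en-2-yl)-4-methoxy-5-methylphenyl (Z)-2-methylbut-2-enoate, via mixed anhydride 9 (not isolated)
Conditions: 7, 8, Et3N, toluene, rt, 1 h; then 6, Cs2CO3 (1.05 equiv), MeCN, 0 °C
Reagents that add atoms: none
Why: Yamaguchi-type mixed-anhydride acylation: only the phenol (pKa about 10) is ionised by Cs2CO3 and the phenoxide attacks the unhindered angeloyl carbonyl of 9 far faster than the neutral primary alcohol can without DMAP, while the cold, nucleophile-free conditions keep the Z double bond from isomerising to the tiglate; no stereocentre.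

Step 4
Reactants: 10 2-(3-hydroxyprop-1-en-2-yl)-4-methoxy-5-methylphenyl (Z)-2-methylbut-2-enoate; 11 tigloyl chloride [(E)-2-methylbut-2-enoyl chloride]
Product: 12 2-{5-methoxy-4-methyl-2-[(Z)-2-methylbut-2-enoyloxy]phenyl}prop-2-en-1-yl (E)-2-methylbut-2-enoate
Conditions: 11 (1.3 equiv), pyridine, CH2Cl2, 0 °C
Reagents that add atoms: none
Why: Acid chloride esterification (nucleophilic acyl substitution) of the only remaining hydroxyl with the thermodynamically stable E-acyl chloride under weakly basic, DMAP-free conditions that neither transfer nor isomerise the aryl angelate; no stereocentre.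

Step 5
Reactants: 12 2-{5-methoxy-4-methyl-2-[(Z)-2-methylbut-2-enoyloxy]phenyl}prop-2-en-1-yl (E)-2-methylbut-2-enoate
Product: 13 {(2R)-2-[5-methoxy-4-methyl-2-((Z)-2-methylbut-2-enoyloxy)phenyl]oxiran-2-yl}methyl (E)-2-methylbut-2-enoate
Conditions: Fe(OTf)2[Me2N-pdp] (2 mol%, of the enantiomeric series that gives (R)-13; pdp = N,N'-bis(pyridin-2-ylmethyl)-2,2'-bipyrrolidine, 4-NMe2 on each pyridine), N-(1,8-naphthaloyl)isoleucine (3 mol%, matched enantiomer), 30% aq. H2O2 (1.5 equiv, syringe pump, 30 min), MeCN, −30 °C
Reagents that add atoms: hydrogen peroxide, OO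
Why: Bio-inspired non-haem iron-catalysed asymmetric epoxidation (oxygen-atom transfer from a chiral high-valent iron-oxo carboxylate, the chemical counterpart of the oxygenase step): the electrophilic oxidant takes the electron-richer 1,1-disubstituted aryl alkene in preference to the two conjugated enoate alkenes, and the C2-symmetric bipyrrolidine ligand with the bulky amino-acid coligand differentiates the enantiotopic faces of α-substituted styrenes, creating the quaternary C8 stereocentre as (R) directly in the target with no later step that could erode it.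

**Compound list**

1 | 4-methoxy-3-methylphenol | COc1ccc(O)cc1C | starting material
2 | 2-bromo-4-methoxy-5-methylphenol | COc1cc(Br)c(O)cc1C | intermediate
3 | bis(pinacolato)diboron | CC1(C)OB(OC1(C)C)B1OC(C)(C)C(C)(C)O1 | starting material
4 | 2-bromoprop-2-en-1-ol | OCC(Br)=C | starting material
5 | 4-methoxy-5-methyl-2-(4,4,5,5-tetramethyl-1,3,2-dioxaborolan-2-yl)phenol | COc1cc(B2OC(C)(C)C(C)(C)O2)c(O)cc1C | intermediate
6 | 2-(3-hydroxyprop-1-en-2-yl)-4-methoxy-5-methylphenol | COc1cc(C(=C)CO)c(O)cc1C | intermediate
7 | angelic acid [(Z)-2-methylbut-2-enoic acid] | C/C=C(/C)C(=O)O | starting material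
8 | 2,4,6-trichlorobenzoyl chloride | O=C(Cl)c1c(Cl)cc(Cl)cc1Cl | starting material
9 | (Z)-2-methylbut-2-enoic 2,4,6-trichlorobenzoic anhydride | C/C=C(/C)C(=O)OC(=O)c1c(Cl)cc(Cl)cc1Cl | intermediate
10 | 2-(3-hydroxyprop-1-en-2-yl)-4-methoxy-5-methylphenyl (Z)-2-methylbut-2-enoate | C/C=C(/C)C(=O)Oc1cc(C)c(OC)cc1C(=C)CO | intermediate
11 | tigloyl chloride [(E)-2-methylbut-2-enoyl chloride] | C/C=C(\C)C(=O)Cl | starting material
12 | 2-{5-methoxy-4-methyl-2-[(Z)-2-methylbut-2-enoyloxy]phenyl}prop-2-en-1-yl (E)-2-methylbut-2-enoate | C/C=C(/C)C(=O)Oc1cc(C)c(OC)cc1C(=C)COC(=O)/C(C)=C/C | intermediate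
13 | {(2R)-2-[5-methoxy-4-methyl-2-((Z)-2-methylbut-2-enoyloxy)phenyl]oxiran-2-yl}methyl (E)-2-methylbut-2-enoate | C/C=C(/C)C(=O)Oc1cc(C)c(OC)cc1[C@]1(COC(=O)/C(C)=C/C)CO1 | target

**Totals**

Total step count: 5. Longest linear sequence: 5 (1 → 2 → 6 → 10 → 12 → 13).

**Three steps most likely to fail, with fallbacks**

Step 5 is the most exposed. The catalyst class is established for α-alkylstyrenes, but here it must choose one of three C=C bonds, the ortho-acyloxy and α-acyloxymethyl groups are untested for ee, and the benzylic epoxide must survive the acidic coligand. Limiting H2O2 and −30 °C address over-oxidation; ee is read by chiral HPLC. Fallback: set out from 10 and use the tartrate-controlled, hydroxyl-directed epoxidation instead. Ti(OiPr)4 (10 mol%), L-(+)-diethyl tartrate (12 mol%), tBuOOH, 4 Å sieves, CH2Cl2, −20 °C epoxidises only the allylic-alcohol olefin. The natural tartrate delivers oxygen to the face that gives (S)-glycidol from allyl alcohol, which here gives 2-[(2S)-2-(hydroxymethyl)oxiran-2-yl]-4-methoxy-5-methylphenyl (Z)-2-methylbut-2-enoate F1. Its descriptor is S only because the CIP order of the two CH2O groups changes; the spatial arrangement is that of 13. Acylation of F1 with 11 and pyridine at 0 °C comes back to the route at 13.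

Step 2 is second. Borylation of an unprotected, electron-rich ortho-bromophenol can suffer protodeboronation, and leftover 3 can borylate and homocouple 4. Fallback: set out from 2 and bring in the C3 unit unoxidised, then oxidise the allylic C–H bond as the plant does. Suzuki–Miyaura coupling of 2 with commercial isopropenylboronic acid pinacol ester (Pd(dppf)Cl2, K3PO4, dioxane/H2O, 80 °C) gives 4-methoxy-5-methyl-2-(prop-1-en-2-yl)phenol F2. Phenoxide acylation with mixed anhydride 9 as in step 3 gives 4-methoxy-5-methyl-2-(prop-1-en-2-yl)phenyl (Z)-2-methylbut-2-enoate F3. Allylic hydroxylation of the isopropenyl methyl with SeO2 (cat.) and tBuOOH in CH2Cl2 (ene reaction then 2,3-sigmatropic shift; the styrenyl olefin is far more nucleophilic than the enoate; any enal is reduced back with NaBH4/CeCl3 at −40 °C) comes back to the route at 10.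

Step 3 is third. It relies on phenoxide-over-alcohol selectivity, on the Z acyl group not isomerising, and on no aryl-to-alkyl acyl migration; the possible by-products are near-inseparable regio- and geometric isomers. Fallback: set out from 6 and differentiate the two oxygens by selective cleavage instead of selective acylation. Exhaustive acylation with 11 (2.5 equiv, pyridine, cat. DMAP) gives 2-{5-methoxy-4-methyl-2-[(E)-2-methylbut-2-enoyloxy]phenyl}prop-2-en-1-yl (E)-2-methylbut-2-enoate F4. Pyrrolidine (1.1 equiv, THF, 0 °C) removes only the aryl ester, which undergoes aminolysis far faster than the alkyl ester, giving 2-(2-hydroxy-5-methoxy-4-methylphenyl)prop-2-en-1-yl (E)-2-methylbut-2-enoate F5. Acylation of the freed phenol with 9 and Cs2CO3 in MeCN at 0 °C then installs the angelate last and comes back to the route at 12.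

**Further compounds**

F1 | step 5 | 2-[(2S)-2-(hydroxymethyl)oxiran-2-yl]-4-methoxy-5-methylphenyl (Z)-2-methylbut-2-enoate | C/C=C(/C)C(=O)Oc1cc(C)c(OC)cc1[C@]1(CO)CO1
F2 | step 2 | 4-methoxy-5-methyl-2-(prop-1-en-2-yl)phenol | COc1cc(C(C)=C)c(O)cc1C
F3 | step 2 | 4-methoxy-5-methyl-2-(prop-1-en-2-yl)phenyl (Z)-2-methylbut-2-enoate | C/C=C(/C)C(=O)Oc1cc(C)c(OC)cc1C(C)=C
F4 | step 3 | 2-{5-methoxy-4-methyl-2-[(E)-2-methylbut-2-enoyloxy]phenyl}prop-2-en-1-yl (E)-2-methylbut-2-enoate | C/C=C(\C)C(=O)Oc1cc(C)c(OC)cc1C(=C)COC(=O)/C(C)=C/C
F5 | step 3 | 2-(2-hydroxy-5-methoxy-4-methylphenyl)prop-2-en-1-yl (E)-2-methylbut-2-enoate | COc1cc(C(=C)COC(=O)/C(C)=C/C)c(O)cc1C
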